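**Plan**

- Retrosynthesis: the four benzyl ethers come off last. Ring E is then cut across C1'–C2' and C5'–C6' (C1' bears the bridge, C3' the oxygen), the alkyne carbon C6' is traced back to an aldehyde, and the three ArCH2–ring A bonds at C2, C4 and C6 are cut back to a 3-(3-hydroxy-5-methoxyphenyl)propanoate.
- Enabling feature: ring E is a benzene with only two substituents, the bridge on C1' and the hydroxyl on C3', in a meta relation. C2', C4', C5' and C6' are plain CH, so a terminal alkyne (C1', C6') and a 2-silyloxybuta-1,3-diene (C2'–C5') supply the whole ring.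
- Forward: ring A is bought as 3-(3,5-dimethoxyphenyl)propanoic acid and desymmetrised by mono-demethylation. Rings B, C and D are attached one at a time by three Friedel–Crafts benzylations (C6, then C2, then C4), the remaining phenol is benzylated, and the ester is taken to the but-3-ynyl chain.
- Ring E is formed last, by cobalt-catalysed [4+2] cycloaddition at the dihydro level, followed by dehydrogenation, desilylation and hydrogenolysis.
- Stereochemistry: the target has no stereocentre and no stereogenic double bond. The only selectivity to be set is the meta regiochemistry of ring E, which the ligand on cobalt controls.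

Key step: step 9

Remark: ring A is numbered from the bridge-bearing carbon (C1; benzyl groups on C2, C4, C6; OH on C3; OMe on C5) and ring E from C1' (bridge) with oxygen on C3'. 3-(3,5-Dimethoxyphenyl)propanoic acid is assumed to be purchasable. Because C2, C4 and C6 finally carry the same group, regioisomeric mono- and bis-benzylated material from steps 3 and 4 converges on 7; compounds 5 and 6 are drawn as the isomers expected to predominate.

**Route**

Step 1
Reactants: 1 3-(3,5-dimethoxyphenyl)propanoic acid
Product: 2 3-(3-hydroxy-5-methoxyphenyl)propanoic acid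
Conditions: NaSEt (4 equiv), DMF, 140 °C; then 1 M HCl
Reagents that add atoms: none
Why: Ethanethiolate cleaves an aryl methyl ether by SN2 attack at the methyl carbon, and the phenoxide formed deactivates the ring so strongly that the second methoxy group should be left untouched, the standard desymmetrisation of 5-alkylresorcinol dimethyl ethers; the carboxylate is a spectator.

Step 2
Reactants: 2 3-(3-hydroxy-5-methoxyphenyl)propanoic acid
Product: 3 methyl 3-(3-hydroxy-5-methoxyphenyl)propanoate
Conditions: MeOH, H2SO4 (cat.), reflux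
Reagents that add atoms: methanol, CO
Why: Fischer esterification in excess methanol converts the acid to the methyl ester needed for the later partial reduction, and the phenol does not react under these conditions.

Step 3
Reactants: 3 methyl 3-(3-hydroxy-5-methoxyphenyl)propanoate; 4 4-(benzyloxy)benzyl alcohol
Product: 5 methyl 3-{2-[4-(benzyloxy)benzyl]-5-hydroxy-3-methoxyphenyl}propanoate
Conditions: 4 (1.0 equiv, slow addition), Sc(OTf)3 (5 mol%), MeNO2/CH2Cl2, 0 °C to rt
Reagents that add atoms: none
Why: Friedel–Crafts benzylation, in which Sc(OTf)3 ionises the benzylic alcohol to a 4-alkoxybenzyl cation that ring A, far more nucleophilic than the anisole-type ring of 4, should take up mainly at C6 (locant 2 in the name of 5), para to the free hydroxyl as the strongest donor, while the new benzyl group lies meta to C2 and C4 and so does not activate them towards a second alkylation under one equivalent of 4.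

Step 4
Reactants: 5 methyl 3-{2-[4-(benzyloxy)benzyl]-5-hydroxy-3-methoxyphenyl}propanoate; 4 4-(benzyloxy)benzyl alcohol
Product: 6 methyl 3-{2,6-bis[4-(benzyloxy)benzyl]-3-hydroxy-5-methoxyphenyl}propanoate
Conditions: 4 (1.1 equiv, slow addition), Sc(OTf)3 (5 mol%), MeNO2/CH2Cl2, rt
Reagents that add atoms: none
Why: Second Friedel–Crafts benzylation under the same catalysis, expected at C2, which is ortho to the hydroxyl and para to the methoxy group, in preference to C4, which has no para donor and is shielded by the methoxy methyl group that the C6 benzyl group turns towards it.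

Step 5
Reactants: 6 methyl 3-{2,6-bis[4-(benzyloxy)benzyl]-3-hydroxy-5-methoxyphenyl}propanoate; 4 4-(benzyloxy)benzyl alcohol
Product: 7 methyl 3-{2,4,6-tris[4-(benzyloxy)benzyl]-3-hydroxy-5-methoxyphenyl}propanoate
Conditions: 4 (1.3 equiv, slow addition), Sc(OTf)3 (10 mol%), MeNO2/CH2Cl2, 40 °C
Reagents that add atoms: none
Why: Third Friedel–Crafts benzylation at C4, the only free position of ring A, which is ortho to both oxygen substituents and so still more nucleophilic than the alkoxyphenyl rings already attached; the hindered site calls for more catalyst and gentle warming, and any O-benzylated material should revert to the C-alkylated product under the acidic conditions.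

Step 6
Reactants: 7 methyl 3-{2,4,6-tris[4-(benzyloxy)benzyl]-3-hydroxy-5-methoxyphenyl}propanoate
Product: 8 methyl 3-{3-(benzyloxy)-2,4,6-tris[4-(benzyloxy)benzyl]-5-methoxyphenyl}propanoate
Conditions: BnBr, K2CO3, DMF, 60 °C
Reagents that add atoms: benzyl bromide, BrCc1ccccc1
Why: Williamson ether synthesis on the phenoxide, which although flanked by two benzyl groups should still react with the unhindered benzylic bromide in a dipolar aprotic solvent, while the methyl ester tolerates anhydrous K2CO3.

Step 7
Reactants: 8 methyl 3-{3-(benzyloxy)-2,4,6-tris[4-(benzyloxy)benzyl]-5-methoxyphenyl}propanoate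
Product: 9 3-{3-(benzyloxy)-2,4,6-tris[4-(benzyloxy)benzyl]-5-methoxyphenyl}propanal
Conditions: i-Bu2AlH (1.1 equiv), CH2Cl2, −78 °C; then MeOH, aq. KNaC4H4O6 (potassium sodium tartrate)
Reagents that add atoms: none
Why: Partial reduction of a methyl ester with one equivalent of i-Bu2AlH at −78 °C stops at the tetrahedral aluminium hemiacetal, which releases the aldehyde only on work-up, and the benzyl and methyl ethers are inert.

Step 8
Reactants: 9 3-{3-(benzyloxy)-2,4,6-tris[4-(benzyloxy)benzyl]-5-methoxyphenyl}propanal; 10 dimethyl (1-diazo-2-oxopropyl)phosphonate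
Product: 11 1-(benzyloxy)-2,4,6-tris[4-(benzyloxy)benzyl]-3-(but-3-yn-1-yl)-5-methoxybenzene
Conditions: 10 (1.3 equiv), K2CO3 (2 equiv), MeOH/THF, 0 °C to rt
Reagents that add atoms: none
Why: Ohira–Bestmann alkynylation (Seyferth–Gilbert homologation), in which methanolysis of 10 gives the diazomethylphosphonate anion that olefinates the aldehyde to a diazoalkene, which loses N2 and undergoes a 1,2-hydride shift to the terminal alkyne under conditions mild enough for an enolisable aldehyde.

Step 9
Reactants: 11 1-(benzyloxy)-2,4,6-tris[4-(benzyloxy)benzyl]-3-(but-3-yn-1-yl)-5-methoxybenzene; 12 2-(trimethylsilyloxy)buta-1,3-diene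
Product: 13 1-(benzyloxy)-2,4,6-tris[4-(benzyloxy)benzyl]-5-methoxy-3-{2-[5-(trimethylsilyloxy)cyclohexa-1,4-dien-1-yl]ethyl}benzene
Conditions: CoBr2 (10 mol%), 2,4,6-trimethyl-N-(pyridin-2-ylmethylidene)aniline (10 mol%), Zn dust (20 mol%), ZnI2 (20 mol%), 12 (2 equiv), CH2Cl2, rt; filtration through Et3N-deactivated silica, used crude
Reagents that add atoms: none
Why: Zn reduces the CoBr2–pyridine-imine complex (divalent cobalt) to a monovalent cobalt species made cationic by ZnI2, which binds the s-cis diene 12 and the terminal alkyne of 11, couples them oxidatively to a cobaltacycle (trivalent cobalt) and releases the cyclohexa-1,4-diene by reductive elimination. The closest known reaction type is the cobalt-catalysed neutral Diels–Alder reaction of unactivated terminal alkynes with 2-substituted buta-1,3-dienes, 2-silyloxy dienes included, in which the ligand on cobalt dictates the regiochemistry. Ring E is closed in an intermolecular [4+2] mode, two carbons (C1', C6') from the alkyne and four (C2'–C5') from the diene, by forming the C1'–C2' and C5'–C6' bonds. No stereocentre is created, since every new ring atom is either sp2 or CH2. The step needs the 1,3 (meta) placement of bridge and silyloxy group instead of the 1,4 (para) one, and chemoselectivity over alkyne cyclotrimerisation. The first is imposed by the N-mesityl pyridine-imine ligand (bisphosphine ligands lead to the para series), the substrate helping only in that its alkyne is terminal, unbranched and three atoms away from crowded ring A, and the second is secured by the excess of diene.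

Step 10
Reactants: 13 1-(benzyloxy)-2,4,6-tris[4-(benzyloxy)benzyl]-5-methoxy-3-{2-[5-(trimethylsilyloxy)cyclohexa-1,4-dien-1-yl]ethyl}benzene
Product: 15 3-(2-{3-(benzyloxy)-2,4,6-tris[4-(benzyloxy)benzyl]-5-methoxyphenyl}ethyl)phenol, via aryl trimethylsilyl ether 14 (not isolated)
Conditions: DDQ (1.05 equiv), toluene, 0 °C to rt; filter; then K2CO3 (cat.), MeOH/THF, rt
Reagents that add atoms: none
Why: Dehydrogenation of a cyclohexa-1,4-diene by DDQ (hydride abstraction from the doubly allylic C5' methylene assisted by the silyloxy group, then proton loss from C2') is fast at or below room temperature, well below the conditions needed to attack the diarylmethane CH2 groups or the benzyl ethers, and the aryl trimethylsilyl ether is then cleaved by base-catalysed methanolysis.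

Step 11
Reactants: 15 3-(2-{3-(benzyloxy)-2,4,6-tris[4-(benzyloxy)benzyl]-5-methoxyphenyl}ethyl)phenol
Product: 16 2,4,6-tris(4-hydroxybenzyl)-3-[2-(3-hydroxyphenyl)ethyl]-5-methoxyphenol
Conditions: H2 (1 atm), 10% Pd/C, EtOAc/MeOH, rt
Reagents that add atoms: none
Why: Catalytic hydrogenolysis cleaves the four O–CH2Ph bonds of the aryl benzyl ethers, while the diarylmethane C–C bonds, the bibenzyl bridge, the methyl ether and the aromatic rings should not be reduced under one atmosphere of hydrogen at room temperature.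

**Compound list**

1 | 3-(3,5-dimethoxyphenyl)propanoic acid | COc1cc(CCC(=O)O)cc(OC)c1 | starting material
2 | 3-(3-hydroxy-5-methoxyphenyl)propanoic acid | COc1cc(O)cc(CCC(=O)O)c1 | intermediate
3 | methyl 3-(3-hydroxy-5-methoxyphenyl)propanoate | COC(=O)CCc1cc(O)cc(OC)c1 | intermediate
4 | 4-(benzyloxy)benzyl alcohol | OCc1ccc(OCc2ccccc2)cc1 | starting material
5 | methyl 3-{2-[4-(benzyloxy)benzyl]-5-hydroxy-3-methoxyphenyl}propanoate | COC(=O)CCc1cc(O)cc(OC)c1Cc1ccc(OCc2ccccc2)cc1 | intermediate
6 | methyl 3-{2,6-bis[4-(benzyloxy)benzyl]-3-hydroxy-5-methoxyphenyl}propanoate | COC(=O)CCc1c(Cc2ccc(OCc3ccccc3)cc2)c(O)cc(OC)c1Cc1ccc(OCc2ccccc2)cc1 | intermediate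
7 | methyl 3-{2,4,6-tris[4-(benzyloxy)benzyl]-3-hydroxy-5-methoxyphenyl}propanoate | COC(=O)CCc1c(Cc2ccc(OCc3ccccc3)cc2)c(O)c(Cc2ccc(OCc3ccccc3)cc2)c(OC)c1Cc1ccc(OCc2ccccc2)cc1 | intermediate
8 | methyl 3-{3-(benzyloxy)-2,4,6-tris[4-(benzyloxy)benzyl]-5-methoxyphenyl}propanoate | COC(=O)CCc1c(Cc2ccc(OCc3ccccc3)cc2)c(OCc2ccccc2)c(Cc2ccc(OCc3ccccc3)cc2)c(OC)c1Cc1ccc(OCc2ccccc2)cc1 | intermediate
9 | 3-{3-(benzyloxy)-2,4,6-tris[4-(benzyloxy)benzyl]-5-methoxyphenyl}propanal | O=CCCc1c(Cc2ccc(OCc3ccccc3)cc2)c(OCc2ccccc2)c(Cc2ccc(OCc3ccccc3)cc2)c(OC)c1Cc1ccc(OCc2ccccc2)cc1 | intermediate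
10 | dimethyl (1-diazo-2-oxopropyl)phosphonate | COP(=O)(OC)C(=[N+]=[N-])C(C)=O | starting material
11 | 1-(benzyloxy)-2,4,6-tris[4-(benzyloxy)benzyl]-3-(but-3-yn-1-yl)-5-methoxybenzene | COc1c(Cc2ccc(OCc3ccccc3)cc2)c(OCc2ccccc2)c(Cc2ccc(OCc3ccccc3)cc2)c(CCC#C)c1Cc1ccc(OCc2ccccc2)cc1 | intermediate
12 | 2-(trimethylsilyloxy)buta-1,3-diene | C=CC(=C)O[Si](C)(C)C | starting material
13 | 1-(benzyloxy)-2,4,6-tris[4-(benzyloxy)benzyl]-5-methoxy-3-{2-[5-(trimethylsilyloxy)cyclohexa-1,4-dien-1-yl]ethyl}benzene | COc1c(Cc2ccc(OCc3ccccc3)cc2)c(OCc2ccccc2)c(Cc2ccc(OCc3ccccc3)cc2)c(CCC2=CCC=C(O[Si](C)(C)C)C2)c1Cc1ccc(OCc2ccccc2)cc1 | intermediate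
14 | 1-(benzyloxy)-2,4,6-tris[4-(benzyloxy)benzyl]-5-methoxy-3-{2-[3-(trimethylsilyloxy)phenyl]ethyl}benzene | COc1c(Cc2ccc(OCc3ccccc3)cc2)c(OCc2ccccc2)c(Cc2ccc(OCc3ccccc3)cc2)c(CCc2cccc(O[Si](C)(C)C)c2)c1Cc1ccc(OCc2ccccc2)cc1 | intermediate (not isolated)
15 | 3-(2-{3-(benzyloxy)-2,4,6-tris[4-(benzyloxy)benzyl]-5-methoxyphenyl}ethyl)phenol | COc1c(Cc2ccc(OCc3ccccc3)cc2)c(OCc2ccccc2)c(Cc2ccc(OCc3ccccc3)cc2)c(CCc2cccc(O)c2)c1Cc1ccc(OCc2ccccc2)cc1 | intermediate
16 | 2,4,6-tris(4-hydroxybenzyl)-3-[2-(3-hydroxyphenyl)ethyl]-5-methoxyphenol | COc1c(Cc2ccc(O)cc2)c(O)c(Cc2ccc(O)cc2)c(CCc2cccc(O)c2)c1Cc1ccc(O)cc1 | target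

**Step count and risks**

Total step count: 11. Longest linear sequence: 11 steps (1 to 16).

Steps most likely to fail:

1. Step 9. The meta regioselectivity may erode with a purely alkyl-substituted alkyne, giving some of the para-oriented diene, and the catalyst may be diverted into alkyne cyclotrimerisation or deactivated by the polyether substrate. A minor para isomer would be removed at phenol 15. Fallback: the aryl ring is brought in preformed by decarboxylative arylation, setting out from ester 8. Saponification (LiOH, THF/MeOH/H2O; then 1 M HCl) should give 3-{3-(benzyloxy)-2,4,6-tris[4-(benzyloxy)benzyl]-5-methoxyphenyl}propanoic acid F1. Condensation with N-hydroxyphthalimide (N,N'-diisopropylcarbodiimide, DMAP cat., CH2Cl2) would give the redox-active 1,3-dioxoisoindolin-2-yl 3-{3-(benzyloxy)-2,4,6-tris[4-(benzyloxy)benzyl]-5-methoxyphenyl}propanoate F2. Nickel-catalysed decarboxylative Negishi coupling of this ester with 3-(benzyloxy)phenylzinc chloride (made from 1-(benzyloxy)-3-bromobenzene, Mg, LiCl, then ZnCl2; NiCl2(dme), 4,4'-di-tert-butyl-2,2'-bipyridine, THF/DMF, rt) should give 1-(benzyloxy)-3-{2-[3-(benzyloxy)phenyl]ethyl}-2,4,6-tris[4-(benzyloxy)benzyl]-5-methoxybenzene F3. Hydrogenolysis of its five benzyl ethers under the conditions of step 11 comes back to the route at target 16.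

2. Step 5. The last benzylation creates a hexasubstituted ring at the position flanked by both oxygen substituents and may stall, while the benzylic cation self-condenses with its own alcohol or alkylates the pendant rings already in place. Fallback: the third C–C bond is made by cross-coupling instead of electrophilic substitution, setting out from bis-benzylated phenol 6. Bromination of the one free position of ring A (NBS, 1.0 equiv, CH2Cl2, 0 °C, dark) should give methyl 3-{2,6-bis[4-(benzyloxy)benzyl]-4-bromo-3-hydroxy-5-methoxyphenyl}propanoate F4. O-Benzylation (BnBr, K2CO3, DMF, 60 °C) would give methyl 3-{3-(benzyloxy)-2,6-bis[4-(benzyloxy)benzyl]-4-bromo-5-methoxyphenyl}propanoate F5. Negishi coupling with 4-(benzyloxy)benzylzinc chloride (from 4-(benzyloxy)benzyl chloride, Zn dust, LiCl; Pd(OAc)2, SPhos, THF, 60 °C) then comes back to the route at 8.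

3. Step 10. DDQ may go on to abstract hydride from the doubly benzylic CH2 groups of the electron-rich diarylmethanes, or the silyl enol ether may hydrolyse before oxidation so that the dihydro ring is no longer dehydrogenated cleanly. Fallback: the ring is aromatised at the enone level without a quinone, setting out from 13. Deliberate hydrolysis and conjugation (aq. HCl, THF, rt) should give 3-(2-{3-(benzyloxy)-2,4,6-tris[4-(benzyloxy)benzyl]-5-methoxyphenyl}ethyl)cyclohex-2-en-1-one F6. Palladium-catalysed aerobic dehydrogenation of this 3-substituted cyclohexenone (Pd(O2CCF3)2, 2-(dimethylamino)pyridine, TsOH, O2 1 atm, DMSO, 80 °C) would give the meta-substituted phenol and comes back to the route at 15.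

**Further compounds**

F1 | step 9 | 3-{3-(benzyloxy)-2,4,6-tris[4-(benzyloxy)benzyl]-5-methoxyphenyl}propanoic acid | OC(=O)CCc1c(Cc2ccc(OCc3ccccc3)cc2)c(OCc2ccccc2)c(Cc2ccc(OCc3ccccc3)cc2)c(OC)c1Cc1ccc(OCc2ccccc2)cc1
F2 | step 9 | 1,3-dioxoisoindolin-2-yl 3-{3-(benzyloxy)-2,4,6-tris[4-(benzyloxy)benzyl]-5-methoxyphenyl}propanoate | O=C(CCc1c(Cc2ccc(OCc3ccccc3)cc2)c(OCc2ccccc2)c(Cc2ccc(OCc3ccccc3)cc2)c(OC)c1Cc1ccc(OCc2ccccc2)cc1)ON1C(=O)c2ccccc2C1=O
F3 | step 9 | 1-(benzyloxy)-3-{2-[3-(benzyloxy)phenyl]ethyl}-2,4,6-tris[4-(benzyloxy)benzyl]-5-methoxybenzene | COc1c(Cc2ccc(OCc3ccccc3)cc2)c(OCc2ccccc2)c(Cc2ccc(OCc3ccccc3)cc2)c(CCc2cccc(OCc3ccccc3)c2)c1Cc1ccc(OCc2ccccc2)cc1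
F4 | step 5 | methyl 3-{2,6-bis[4-(benzyloxy)benzyl]-4-bromo-3-hydroxy-5-methoxyphenyl}propanoate | COC(=O)CCc1c(Cc2ccc(OCc3ccccc3)cc2)c(O)c(Br)c(OC)c1Cc1ccc(OCc2ccccc2)cc1
F5 | step 5 | methyl 3-{3-(benzyloxy)-2,6-bis[4-(benzyloxy)benzyl]-4-bromo-5-methoxyphenyl}propanoate | COC(=O)CCc1c(Cc2ccc(OCc3ccccc3)cc2)c(OCc2ccccc2)c(Br)c(OC)c1Cc1ccc(OCc2ccccc2)cc1
F6 | step 10 | 3-(2-{3-(benzyloxy)-2,4,6-tris[4-(benzyloxy)benzyl]-5-methoxyphenyl}ethyl)cyclohex-2-en-1-one | COc1c(Cc2ccc(OCc3ccccc3)cc2)c(OCc2ccccc2)c(Cc2ccc(OCc3ccccc3)cc2)c(CCC2=CC(=O)CCC2)c1Cc1ccc(OCc2ccccc2)cc1
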